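## Retrosynthetic overview

1. The target is a 2,6-cis-oxane (O1, C2 aryl, C4 OH, C6 arylethyl; 2S,4S,6S) with an axial C4 hydroxyl. The carbinol is traced back to an oxan-4-one by equatorial hydride delivery, and both phenols are carried as TBS ethers and released last.
2. The oxan-4-one is traced back to a catalytic enantioselective hetero-Diels–Alder reaction that makes C5–C6 and O1–C2 in one operation from two achiral halves: a 2-silyloxydiene (C2–C5) and an aldehyde (C6=O1).
3. Enabling feature: O1 and the C4 oxygen stand 1,3 on the oxane ring and C2 is benzylic to a guaiacyl ring. C2–C3–C4(O)–C5 is therefore a latent 1-aryl-3-silyloxybutadiene (the silyl dienol ether of dehydrozingerone), and C6–O1 is the carbonyl of a 3-arylpropanal.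
4. The oxane is the only ring formed, and it is formed in the key step. The diene comes from dehydrozingerone in two steps and the aldehyde from ethyl dihydroferulate in two steps.

Key step: step 5

Abbreviations: TBS = tert-butyldimethylsilyl, TES = triethylsilyl. Catalyst notation: CrCl(L) is the chromium chloride complex (trivalent chromium) of L = C27H29NO2, the doubly deprotonated Schiff base of 3-(1-adamantyl)-2-hydroxy-5-methylbenzaldehyde and (1R,2S)-1-aminoindan-2-ol.

Remark (assumption): the (1R,2S) antipode of CrCl(L) is assumed to expose the aldehyde face that leads to (6S), the sense expected for this catalyst class with unbranched aliphatic aldehydes; should the first run show the opposite sense, the (1S,2R) antipode is used with no other change.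

## Route

Step 1
Reactants: 1 (E)-4-(4-hydroxy-3-methoxyphenyl)but-3-en-2-one (dehydrozingerone)
Product: 2 (E)-4-[4-(tert-butyldimethylsilyloxy)-3-methoxyphenyl]but-3-en-2-one
Conditions: TBSCl, imidazole, DMF, rt
Reagents that add atoms: tert-butyldimethylsilyl chloride (TBSCl), CC(C)(C)[Si](C)(C)Cl
Why: Imidazole-promoted silylation of the phenol (silyl ether formation) should be clean because the phenol is the only nucleophilic site and the enone is inert.

Step 2
Reactants: 2 (E)-4-[4-(tert-butyldimethylsilyloxy)-3-methoxyphenyl]but-3-en-2-one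
Product: 3 (E)-1-[4-(tert-butyldimethylsilyloxy)-3-methoxyphenyl]-3-(triethylsilyloxy)buta-1,3-diene
Conditions: TESOTf, Et3N, Et2O, 0 °C; cold aq. NaHCO3 work-up, used without chromatography
Reagents that add atoms: triethylsilyl trifluoromethanesulfonate (TESOTf), CC[Si](CC)(CC)OS(=O)(=O)C(F)(F)F
Why: Soft enolization with a silyl triflate and an amine base (silyl enol ether formation) can only occur at the methyl group, so a single cross-conjugated 2-silyloxydiene should form with the E styryl geometry untouched.

Step 3
Reactants: 4 ethyl 3-(4-hydroxy-3-methoxyphenyl)propanoate (ethyl dihydroferulate)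
Product: 5 ethyl 3-[4-(tert-butyldimethylsilyloxy)-3-methoxyphenyl]propanoate
Conditions: TBSCl, imidazole, DMF, rt
Reagents that add atoms: tert-butyldimethylsilyl chloride (TBSCl), CC(C)(C)[Si](C)(C)Cl
Why: Phenol silylation as in step 1; the ester is inert.

Step 4
Reactants: 5 ethyl 3-[4-(tert-butyldimethylsilyloxy)-3-methoxyphenyl]propanoate
Product: 7 3-[4-(tert-butyldimethylsilyloxy)-3-methoxyphenyl]propanal, via aluminium hemiacetal 6 (not isolated)
Conditions: i-Bu2AlH (1.1 equiv), CH2Cl2, −78 °C; MeOH, then aq. potassium sodium tartrate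
Reagents that add atoms: none
Why: Partial reduction of an ester with i-Bu2AlH should stop at the tetrahedral aluminium hemiacetal 6, which is stable at −78 °C and collapses to the aldehyde only on aqueous work-up; the aryl silyl ether is inert.

Step 5
Reactants: 3 (E)-1-[4-(tert-butyldimethylsilyloxy)-3-methoxyphenyl]-3-(triethylsilyloxy)buta-1,3-diene, 7 3-[4-(tert-butyldimethylsilyloxy)-3-methoxyphenyl]propanal
Product: 9 (2S,6S)-2-[4-(tert-butyldimethylsilyloxy)-3-methoxyphenyl]-6-{2-[4-(tert-butyldimethylsilyloxy)-3-methoxyphenyl]ethyl}oxan-4-one, via triethylsilyl enol ether cycloadduct 8 (not isolated)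
Conditions: (1R,2S)-CrCl(C27H29NO2) (5 mol %), powdered 4 Å MS, neat or minimal t-BuOMe, rt; then TFA (cat.), wet CH2Cl2, 0 °C
Reagents that add atoms: none
Why: The chromium-bound aldehyde 7 (Lewis acid activation) should undergo a concerted, asynchronous normal-demand hetero-Diels–Alder reaction with the s-cis conformer of diene 3, the CH2 terminus bonding to the carbonyl carbon (C5–C6) while the carbonyl oxygen closes onto the styryl terminus (O1–C2), after which TFA protonates enol ether 8 at C3 and releases ketone 9. The closest known reaction type is the enantioselective hetero-Diels–Alder reaction of 1-substituted 3-silyloxybutadienes with unactivated aliphatic aldehydes under tridentate Schiff-base chromium chloride catalysis, which gives 2,6-cis-oxan-4-ones. The oxane ring is closed as an intermolecular [4+2] cycloaddition, C2 to C5 coming from the diene and C6 plus O1 from the aldehyde; a stepwise path (Mukaiyama aldol then 6-endo oxa-Michael closure) would make the same two bonds and the same ketone. C6 is set by the catalyst, whose adamantyl and indane groups leave one face of the coordinated aldehyde open, and C2 is set relative to C6 by the endo transition state together with the fixed E geometry of the diene, which should give the 2,6-cis (2S,6S) adduct. The step needs regioselectivity (the 3-silyloxy group makes the CH2 terminus the nucleophilic end, reinforced by the electron-rich aryl at the other terminus), endo and enantiofacial selectivity (catalyst), and tolerance of the aryl silyl ethers (neutral conditions over molecular sieves, brief cold acid).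

Step 6
Reactants: 9 (2S,6S)-2-[4-(tert-butyldimethylsilyloxy)-3-methoxyphenyl]-6-{2-[4-(tert-butyldimethylsilyloxy)-3-methoxyphenyl]ethyl}oxan-4-one
Product: 10 (2S,4S,6S)-2-[4-(tert-butyldimethylsilyloxy)-3-methoxyphenyl]-6-{2-[4-(tert-butyldimethylsilyloxy)-3-methoxyphenyl]ethyl}oxan-4-ol
Conditions: LiBH(s-Bu)3 (L-Selectride), THF, −78 °C; AcOH quench
Reagents that add atoms: none
Why: Stereoselective ketone reduction by a bulky trialkylborohydride: in the chair with the C2 and C6 substituents equatorial the reagent should attack from the equatorial direction, away from the axial hydrogens at C2 and C6, and set C4 as the axial (4S) alcohol.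

Step 7
Reactants: 10 (2S,4S,6S)-2-[4-(tert-butyldimethylsilyloxy)-3-methoxyphenyl]-6-{2-[4-(tert-butyldimethylsilyloxy)-3-methoxyphenyl]ethyl}oxan-4-ol
Product: 11 (2S,4S,6S)-2-(4-hydroxy-3-methoxyphenyl)-6-[2-(4-hydroxy-3-methoxyphenyl)ethyl]oxan-4-ol
Conditions: n-Bu4NF, AcOH, THF, 0 °C to rt
Reagents that add atoms: none
Why: Fluoride-mediated cleavage of aryl silyl ethers is fast and leaves the secondary alcohol and the benzylic ring ether untouched, and the acetic acid buffer should prevent phenoxide-triggered ring opening through a para-quinone methide.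

## Compound list

1 | (E)-4-(4-hydroxy-3-methoxyphenyl)but-3-en-2-one (dehydrozingerone) | COc1cc(/C=C/C(C)=O)ccc1O | starting material
2 | (E)-4-[4-(tert-butyldimethylsilyloxy)-3-methoxyphenyl]but-3-en-2-one | COc1cc(/C=C/C(C)=O)ccc1O[Si](C)(C)C(C)(C)C | intermediate
3 | (E)-1-[4-(tert-butyldimethylsilyloxy)-3-methoxyphenyl]-3-(triethylsilyloxy)buta-1,3-diene | COc1cc(/C=C/C(=C)O[Si](CC)(CC)CC)ccc1O[Si](C)(C)C(C)(C)C | intermediate
4 | ethyl 3-(4-hydroxy-3-methoxyphenyl)propanoate | CCOC(=O)CCc1ccc(O)c(OC)c1 | starting material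
5 | ethyl 3-[4-(tert-butyldimethylsilyloxy)-3-methoxyphenyl]propanoate | CCOC(=O)CCc1ccc(O[Si](C)(C)C(C)(C)C)c(OC)c1 | intermediate
6 | {1-ethoxy-3-[4-(tert-butyldimethylsilyloxy)-3-methoxyphenyl]propoxy}diisobutylalane (aluminium hemiacetal, racemic at the acetal carbon, not isolated) | CCOC(CCc1ccc(O[Si](C)(C)C(C)(C)C)c(OC)c1)O[Al](CC(C)C)CC(C)C | intermediate
7 | 3-[4-(tert-butyldimethylsilyloxy)-3-methoxyphenyl]propanal | O=CCCc1ccc(O[Si](C)(C)C(C)(C)C)c(OC)c1 | intermediate
8 | (2S,6S)-2-[4-(tert-butyldimethylsilyloxy)-3-methoxyphenyl]-6-{2-[4-(tert-butyldimethylsilyloxy)-3-methoxyphenyl]ethyl}-4-(triethylsilyloxy)-5,6-dihydro-2H-pyran (2,6-cis, not isolated) | COc1cc(CC[C@H]2CC(O[Si](CC)(CC)CC)=C[C@@H](c3ccc(O[Si](C)(C)C(C)(C)C)c(OC)c3)O2)ccc1O[Si](C)(C)C(C)(C)C | intermediate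
9 | (2S,6S)-2-[4-(tert-butyldimethylsilyloxy)-3-methoxyphenyl]-6-{2-[4-(tert-butyldimethylsilyloxy)-3-methoxyphenyl]ethyl}oxan-4-one (2,6-cis) | COc1cc(CC[C@H]2CC(=O)C[C@@H](c3ccc(O[Si](C)(C)C(C)(C)C)c(OC)c3)O2)ccc1O[Si](C)(C)C(C)(C)C | intermediate
10 | (2S,4S,6S)-2-[4-(tert-butyldimethylsilyloxy)-3-methoxyphenyl]-6-{2-[4-(tert-butyldimethylsilyloxy)-3-methoxyphenyl]ethyl}oxan-4-ol (2,6-cis, axial OH) | COc1cc(CC[C@H]2C[C@H](O)C[C@@H](c3ccc(O[Si](C)(C)C(C)(C)C)c(OC)c3)O2)ccc1O[Si](C)(C)C(C)(C)C | intermediate
11 | (2S,4S,6S)-2-(4-hydroxy-3-methoxyphenyl)-6-[2-(4-hydroxy-3-methoxyphenyl)ethyl]oxan-4-ol | COc1cc(CC[C@H]2C[C@H](O)C[C@@H](c3ccc(O)c(OC)c3)O2)ccc1O | target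

## Step count and risks

Total step count: 7. Longest linear sequence: 5 steps (1 → 2 → 3 → 9 → 10 → 11, or equally 4 → 5 → 7 → 9 → 10 → 11).

Steps most likely to fail:

1. Step 5. The cycloaddition of an unactivated aliphatic aldehyde with a styryl silyloxydiene may be sluggish, the diene may hydrolyse before it reacts, and enantiofacial control may be incomplete. The fallback sets out from enone 2 and aldehyde 7 and builds the same ketone stepwise. An asymmetric boron aldol reaction of the methyl ketone (chlorodiisopinocampheylborane of the antipode that gives the S carbinol, Et3N, Et2O, −78 °C, then 7, buffered H2O2 work-up) should give (1E,5S)-1,7-bis[4-(tert-butyldimethylsilyloxy)-3-methoxyphenyl]-5-hydroxyhept-1-en-3-one F1. Its 6-endo oxa-Michael cyclization under thermodynamic control (Amberlyst-15, CH2Cl2, rt) should place both substituents equatorially and comes back to the route at ketone 9.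

2. Step 6. Equatorial hydride delivery may be incomplete, or the basic borohydride may enolize the β-alkoxy ketone and open the ring by retro-oxa-Michael reaction. The fallback sets out from ketone 9 and replaces reagent control by inversion. NaBH4 (MeOH, 0 °C) should attack axially and give the equatorial alcohol (2S,4R,6S)-2-[4-(tert-butyldimethylsilyloxy)-3-methoxyphenyl]-6-{2-[4-(tert-butyldimethylsilyloxy)-3-methoxyphenyl]ethyl}oxan-4-ol F2. Mitsunobu inversion (4-nitrobenzoic acid, PPh3, DIAD, toluene, 0 °C to rt) should give the axial ester (2S,4S,6S)-2-[4-(tert-butyldimethylsilyloxy)-3-methoxyphenyl]-6-{2-[4-(tert-butyldimethylsilyloxy)-3-methoxyphenyl]ethyl}oxan-4-yl 4-nitrobenzoate F3. K2CO3 in MeOH should then cleave the ester and both aryl silyl ethers together, so the fallback comes back to the route at target 11.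

3. Step 4. The hemiacetal may collapse before the quench, leading to over-reduction to the primary alcohol and a mixture of oxidation levels. The fallback sets out from ester 5 and makes over-reduction the intended outcome. Excess i-Bu2AlH (2.5 equiv, CH2Cl2, −78 to 0 °C) should give 3-[4-(tert-butyldimethylsilyloxy)-3-methoxyphenyl]propan-1-ol F4. Dess–Martin periodinane oxidation (NaHCO3, CH2Cl2, rt) then comes back to the route at aldehyde 7.

## Further compounds

F1 | step 5 | (1E,5S)-1,7-bis[4-(tert-butyldimethylsilyloxy)-3-methoxyphenyl]-5-hydroxyhept-1-en-3-one | COc1cc(CC[C@H](O)CC(=O)/C=C/c2ccc(O[Si](C)(C)C(C)(C)C)c(OC)c2)ccc1O[Si](C)(C)C(C)(C)C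
F2 | step 6 | (2S,4R,6S)-2-[4-(tert-butyldimethylsilyloxy)-3-methoxyphenyl]-6-{2-[4-(tert-butyldimethylsilyloxy)-3-methoxyphenyl]ethyl}oxan-4-ol | COc1cc(CC[C@H]2C[C@@H](O)C[C@@H](c3ccc(O[Si](C)(C)C(C)(C)C)c(OC)c3)O2)ccc1O[Si](C)(C)C(C)(C)C
F3 | step 6 | (2S,4S,6S)-2-[4-(tert-butyldimethylsilyloxy)-3-methoxyphenyl]-6-{2-[4-(tert-butyldimethylsilyloxy)-3-methoxyphenyl]ethyl}oxan-4-yl 4-nitrobenzoate | COc1cc(CC[C@H]2C[C@H](OC(=O)c4ccc(cc4)[N+](=O)[O-])C[C@@H](c3ccc(O[Si](C)(C)C(C)(C)C)c(OC)c3)O2)ccc1O[Si](C)(C)C(C)(C)C
F4 | step 4 | 3-[4-(tert-butyldimethylsilyloxy)-3-methoxyphenyl]propan-1-ol | OCCCc1ccc(O[Si](C)(C)C(C)(C)C)c(OC)c1
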